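**Retrosynthetic overview**
1. Target ⇐ global O-debenzylation of its hexabenzyl ether by neutral hydrogenolysis.
2. The cis (2R,3R) pair of the 3-linked eriodictyol half (unit E) ⇐ catalytic asymmetric syn-hydrogenation that dearomatizes the γ-pyrone ring of a flat 2,3-diarylchromone (key step, sets both centres at once).
3. The (2S) centre of the 8-linked naringenin half (unit N) ⇐ asymmetric conjugate arylation that dearomatizes a 2-unsubstituted chromone ring with 4-(benzyloxy)phenylboronic acid.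
4. C-3(E)–C-8(N) bond ⇐ borylation/Suzuki–Miyaura coupling of a quercetin 3-triflate (from rutin) with an 8-iodochromone (from 2',4',6'-trihydroxyacetophenone).
5. Ring order: the pyrone of unit N is built on the acetophenone and the pyrone of unit E comes with rutin; the two flat benzopyrones are joined, then the N pyranone and last the E pyranone are saturated.

**Assumptions**
- The SMILES is taken literally: C-2 and C-3 of unit E are both R, which places the two aryl groups cis (the less stable, epimerizable arrangement); unit N is 2S.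
- The C-3(E)–C-8(N) axis of the flat coupled intermediates is hindered; they are used as atropisomer mixtures (axis not drawn), which converge once C-3(E) becomes sp3.
- The ligand antipode in step 7 is assigned by analogy; if a first run shows the opposite sense, the mirror-image ligand is used. For step 8, the enantiomer of t-BuPHOX that delivers (2R,3R) is fixed in a first run.

**Route**

Step 1
Reactants: 1 rutin (quercetin 3-O-rutinoside)
Product: 3 7,3',4'-tri-O-benzylquercetin, via tribenzylrutin 2 (not isolated)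
Conditions: BnBr (3.3 equiv), K2CO3, DMF, 60 °C, N2; filter, concentrate; then conc. HCl, EtOH, reflux
Reagents that add atoms: benzyl bromide, BrCc1ccccc1
Why: Williamson O-benzylation reaches only the 7-, 3'- and 4'-phenols (3-O carries the sugar, 5-OH is hydrogen-bonded to C-4=O), and acid-catalysed glycoside hydrolysis then frees the 3-OH alone.

Step 2
Reactants: 3 7,3',4'-tri-O-benzylquercetin
Product: 4 quercetin 3-triflate [7-(benzyloxy)-2-[3,4-bis(benzyloxy)phenyl]-5-hydroxy-4-oxo-4H-chromen-3-yl trifluoromethanesulfonate]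
Conditions: PhNTf2 (1.1 equiv), Et3N, DMAP (cat.), CH2Cl2, 0 °C to rt
Reagents that add atoms: N-phenylbis(trifluoromethanesulfonimide), O=S(=O)(N(c1ccccc1)S(=O)(=O)C(F)(F)F)C(F)(F)F
Why: O-sulfonylation with a mild triflyl donor occurs at the enolic 3-OH, which is far more nucleophilic than the chelated 5-OH, giving the enol triflate needed as cross-coupling electrophile.

Step 3
Reactants: 5 2',4',6'-trihydroxyacetophenone
Product: 6 1-[2,4-bis(benzyloxy)-6-hydroxyphenyl]ethan-1-one
Conditions: BnBr (2.1 equiv), K2CO3, DMF, 0 °C to rt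
Reagents that add atoms: benzyl bromide, BrCc1ccccc1
Why: Williamson etherification of the two non-chelated phenols; the OH hydrogen-bonded to the acetyl group stays free and later becomes the ring oxygen.

Step 4
Reactants: 6 1-[2,4-bis(benzyloxy)-6-hydroxyphenyl]ethan-1-one
Product: 7 1-[4,6-bis(benzyloxy)-2-hydroxy-3-iodophenyl]ethan-1-one
Conditions: NIS (1.05 equiv), CF3CO2H (10 mol %), MeCN, 0 °C to rt, dark
Reagents that add atoms: N-iodosuccinimide, O=C1CCC(=O)N1I
Why: Electrophilic aromatic iodination goes ortho to the free phenol (position 3, para to a benzyloxy group), the less hindered of the two open positions, so iodine sits on the carbon that becomes C-8 of the chromone.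

Step 5
Reactants: 7 1-[4,6-bis(benzyloxy)-2-hydroxy-3-iodophenyl]ethan-1-one
Product: 9 iodochromone [5,7-bis(benzyloxy)-8-iodo-4H-chromen-4-one], via enaminone 8 (not isolated)
Conditions: Me2NCH(OMe)2 (3 equiv), toluene, 95 °C; evaporate; then conc. HCl, CH2Cl2, 40 °C
Reagents that add atoms: N,N-dimethylformamide dimethyl acetal, COC(OC)N(C)C
Why: Condensation at the acetyl methyl group gives the enaminone, and acid-promoted 6-endo cyclization with loss of dimethylamine (enaminone chromone synthesis) builds the γ-pyrone ring with C-2 unsubstituted.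

Step 6
Reactants: 9 iodochromone; 4 quercetin 3-triflate
Product: 11 flavone–chromone [3-[5,7-bis(benzyloxy)-4-oxo-4H-chromen-8-yl]-7-(benzyloxy)-2-[3,4-bis(benzyloxy)phenyl]-5-hydroxy-4H-chromen-4-one, atropisomer mixture], via boronate 10 (not isolated)
Conditions: B2pin2 (1.1 equiv), Pd(dppf)Cl2 (5 mol %), KOAc, 1,4-dioxane, 90 °C; then 4 (0.9 equiv), Pd(OAc)2 (5 mol %), SPhos (10 mol %), K3PO4, H2O (dioxane/H2O 10:1), 80 °C
Reagents that add atoms: bis(pinacolato)diboron, CC1(C)OB(OC1(C)C)B1OC(C)(C)C(C)(C)O1 (supplies the boron group of 10 only; none of its atoms remain in 11)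
Why: Miyaura borylation of the aryl iodide followed in the same pot by Suzuki–Miyaura coupling with the enol triflate, using a bulky biarylphosphine suited to di-ortho-substituted partners, forms the C-3(E)–C-8(N) bond; no stereocentre is formed.

Step 7
Reactants: 11 flavone–chromone; 12 4-(benzyloxy)phenylboronic acid
Product: 13 flavone–flavanone [3-[(2S)-5,7-bis(benzyloxy)-2-[4-(benzyloxy)phenyl]-4-oxo-3,4-dihydro-2H-chromen-8-yl]-7-(benzyloxy)-2-[3,4-bis(benzyloxy)phenyl]-5-hydroxy-4H-chromen-4-one]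
Conditions: 12 (3 equiv), Pd(OCOCF3)2 (10 mol %), (R)-t-BuPyOx (12 mol %), NH4PF6 (30 mol %), H2O (5 equiv), ClCH2CH2Cl, 60 °C
Reagents that add atoms: none
Why: Hayashi–Miyaura-type asymmetric conjugate addition under cationic divalent palladium/pyridine-oxazoline catalysis adds the aryl group to C-2 of the only β-unsubstituted pyrone (the 2,3-diaryl pyrone of unit E is inert), the (R)-ligand steering it to the Re face to give the (2S)-flavanone, and the base-free protonolysis of the palladium enolate by water avoids racemization through the chalcone.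

Step 8
Reactants: 13 flavone–flavanone
Product: 14 hexabenzyl cis-biflavanone [(2R,3R)-3-[(2S)-5,7-bis(benzyloxy)-2-[4-(benzyloxy)phenyl]-4-oxo-3,4-dihydro-2H-chromen-8-yl]-7-(benzyloxy)-2-[3,4-bis(benzyloxy)phenyl]-5-hydroxy-2,3-dihydro-4H-chromen-4-one]
Conditions: [Ir(cod)(t-BuPHOX)][B(3,5-(CF3)2C6H3)4] (5 mol %, ligand enantiomer chosen for the 2R,3R configuration), H2 (80 bar), CH2Cl2, 40 °C; short silica plug, no base
Reagents that add atoms: none
Why: Proposed new method: a cationic iridium phosphinooxazoline complex hydrogenates the tetrasubstituted C-2=C-3 bond of the 2,3-diaryl γ-pyrone by migratory insertion and reductive elimination on one alkene face, so both hydrogens arrive syn and the two aryl groups end up cis, with the ligand choosing the face that gives (2R,3R); the closest known reactions are iridium N,P-catalysed asymmetric hydrogenations of tetrasubstituted and oxygen-heterocyclic olefins and asymmetric hydrogenations of 2-substituted chromones and flavones to chromanones, and the neutral medium leaves the kinetic cis pair and the (2S) centre untouched while both atropisomers converge on one product.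

Step 9
Reactants: 14 hexabenzyl cis-biflavanone
Product: 15 target [(2R,3R)-2-(3,4-dihydroxyphenyl)-3-[(2S)-5,7-dihydroxy-2-(4-hydroxyphenyl)-4-oxo-3,4-dihydro-2H-chromen-8-yl]-5,7-dihydroxy-2,3-dihydro-4H-chromen-4-one]
Conditions: H2 (1 atm), 10 % Pd/C, EtOAc/MeOH 1:1, rt; filter, evaporate below 30 °C
Reagents that add atoms: none
Why: Heterogeneous hydrogenolysis of the six benzyl ethers at room temperature under neutral conditions leaves the ketones and the benzylic C-2–O bonds intact and gives no acid or base that could epimerize C-3(E) or open either pyranone ring.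

**Compound list**
1 | rutin (quercetin 3-O-rutinoside) | C[C@H]1[C@@H]([C@H]([C@H]([C@@H](O1)OC[C@@H]2[C@H]([C@@H]([C@H]([C@@H](O2)OC3=C(OC4=CC(=CC(=C4C3=O)O)O)C5=CC(=C(C=C5)O)O)O)O)O)O)O)O | starting material
2 | 7,3',4'-tri-O-benzylrutin | C[C@H]1[C@@H]([C@H]([C@H]([C@@H](O1)OC[C@@H]2[C@H]([C@@H]([C@H]([C@@H](O2)OC3=C(OC4=CC(=CC(=C4C3=O)O)OCc5ccccc5)C6=CC(=C(C=C6)OCc7ccccc7)OCc8ccccc8)O)O)O)O)O)O | intermediate (not isolated)
3 | 7,3',4'-tri-O-benzylquercetin [7-(benzyloxy)-2-[3,4-bis(benzyloxy)phenyl]-3,5-dihydroxy-4H-chromen-4-one] | O=c1c(O)c(-c2ccc(OCc3ccccc3)c(OCc3ccccc3)c2)oc2cc(OCc3ccccc3)cc(O)c12 | intermediate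
4 | 7-(benzyloxy)-2-[3,4-bis(benzyloxy)phenyl]-5-hydroxy-4-oxo-4H-chromen-3-yl trifluoromethanesulfonate | O=c1c(OS(=O)(=O)C(F)(F)F)c(-c2ccc(OCc3ccccc3)c(OCc3ccccc3)c2)oc2cc(OCc3ccccc3)cc(O)c12 | intermediate
5 | 2',4',6'-trihydroxyacetophenone | CC(=O)c1c(O)cc(O)cc1O | starting material
6 | 1-[2,4-bis(benzyloxy)-6-hydroxyphenyl]ethan-1-one | CC(=O)c1c(O)cc(OCc2ccccc2)cc1OCc1ccccc1 | intermediate
7 | 1-[4,6-bis(benzyloxy)-2-hydroxy-3-iodophenyl]ethan-1-one | CC(=O)c1c(O)c(I)c(OCc2ccccc2)cc1OCc1ccccc1 | intermediate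
8 | (E)-1-[4,6-bis(benzyloxy)-2-hydroxy-3-iodophenyl]-3-(dimethylamino)prop-2-en-1-one | CN(C)/C=C/C(=O)c1c(O)c(I)c(OCc2ccccc2)cc1OCc1ccccc1 | intermediate (not isolated)
9 | 5,7-bis(benzyloxy)-8-iodo-4H-chromen-4-one | O=c1ccoc2c(I)c(OCc3ccccc3)cc(OCc3ccccc3)c12 | intermediate
10 | 5,7-bis(benzyloxy)-8-(4,4,5,5-tetramethyl-1,3,2-dioxaborolan-2-yl)-4H-chromen-4-one | O=c1ccoc2c(B3OC(C)(C)C(C)(C)O3)c(OCc3ccccc3)cc(OCc3ccccc3)c12 | intermediate (not isolated)
11 | 3-[5,7-bis(benzyloxy)-4-oxo-4H-chromen-8-yl]-7-(benzyloxy)-2-[3,4-bis(benzyloxy)phenyl]-5-hydroxy-4H-chromen-4-one (atropisomer mixture) | O=c1ccoc2c1c(OCc1ccccc1)cc(OCc1ccccc1)c2-c1c(-c2ccc(OCc3ccccc3)c(OCc3ccccc3)c2)oc2cc(OCc3ccccc3)cc(O)c2c1=O | intermediate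
12 | 4-(benzyloxy)phenylboronic acid | OB(O)c1ccc(OCc2ccccc2)cc1 | starting material
13 | 3-[(2S)-5,7-bis(benzyloxy)-2-[4-(benzyloxy)phenyl]-4-oxo-3,4-dihydro-2H-chromen-8-yl]-7-(benzyloxy)-2-[3,4-bis(benzyloxy)phenyl]-5-hydroxy-4H-chromen-4-one (atropisomer mixture) | O=C1C[C@@H](c2ccc(OCc3ccccc3)cc2)Oc2c1c(OCc1ccccc1)cc(OCc1ccccc1)c2-c1c(-c2ccc(OCc3ccccc3)c(OCc3ccccc3)c2)oc2cc(OCc3ccccc3)cc(O)c2c1=O | intermediate
14 | (2R,3R)-3-[(2S)-5,7-bis(benzyloxy)-2-[4-(benzyloxy)phenyl]-4-oxo-3,4-dihydro-2H-chromen-8-yl]-7-(benzyloxy)-2-[3,4-bis(benzyloxy)phenyl]-5-hydroxy-2,3-dihydro-4H-chromen-4-one (2,3-cis) | O=C1C[C@@H](c2ccc(OCc3ccccc3)cc2)Oc2c1c(OCc1ccccc1)cc(OCc1ccccc1)c2[C@H]1C(=O)c2c(O)cc(OCc3ccccc3)cc2O[C@H]1c1ccc(OCc2ccccc2)c(OCc2ccccc2)c1 | intermediate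
15 | (2R,3R)-2-(3,4-dihydroxyphenyl)-3-[(2S)-5,7-dihydroxy-2-(4-hydroxyphenyl)-4-oxo-3,4-dihydro-2H-chromen-8-yl]-5,7-dihydroxy-2,3-dihydro-4H-chromen-4-one (CNP0105436.1) | O=C1C[C@@H](c2ccc(O)cc2)Oc2c1c(O)cc(O)c2[C@H]1C(=O)c2c(O)cc(O)cc2O[C@H]1c1ccc(O)c(O)c1 | target

**Step count**
Total steps: 9. Longest linear sequence: 7 (5 → 6 → 7 → 9 → 11 → 13 → 14 → 15, steps 3 to 9).

**Three steps most likely to fail, with fallbacks**

Step 8 (key hydrogenation). The tetrasubstituted, doubly ortho-flanked alkene may not bind the iridium catalyst, or the hindered axis may override the ligand. The fallback sets out from 13 and comes back at 14, and replaces syn-H2 addition by separate hydride and proton delivery. Copper hydride 1,4-hydrosilylation (Cu(OAc)2 5 mol %, (R)-DTBM-SEGPHOS, (EtO)2MeSiH 2.2 equiv, toluene, −20 °C) puts hydride on C-2(E) under ligand control and silylates the 5-OH, giving the bis-silylated 2H-chromene enol ether F1. Its C-2(E) has the spatial arrangement of 14 but the descriptor S, because the priorities change. Silane is limited to 2.2 equiv and the temperature kept low to spare the flanked ketone of unit N. Protonation of F1 with AcOH/n-Bu4NF in THF at −78 °C is kinetic: the 2-aryl group sits pseudoaxial to avoid strain with the 3-aryl group, the proton enters C-3 from the opposite face, and the cis ketone 14 results.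

Step 6 (hindered coupling). The 2,6-dioxygenated boronate 10 may protodeboronate faster than it couples, and aqueous base may hydrolyse triflate 4. The fallback sets out from 9 (with 4) and comes back at 11, using a neutral tin nucleophile without water or base. Iodide 9 with Me3SnSnMe3 and Pd(PPh3)4 in toluene at 100 °C gives the 8-(trimethylstannyl)chromone F2. Copper-assisted Stille coupling of F2 with 4 (Pd(PPh3)4, CuI, LiCl, DMF, 80 °C) gives 11.

Step 7 (conjugate arylation). The electron-rich 5,7-dioxygenated chromone with its bulky 8-substituent may react slowly, or the hindered axis may erode the selectivity. The fallback sets out from 11 and comes back at 14, and gives up catalyst control at this centre in favour of a later diastereomer separation. Achiral addition (Pd(OCOCF3)2, 2,2'-bipyridine, same solvent system) gives 13 together with its C-2(N) epimer F3. The pair is taken through step 8, where the axis becomes free to rotate. The product 14 and its (2R)-unit-N diastereomer F4 are then ordinary diastereomers and are separated by chromatography on silica without base.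

**Further compounds**
F1 | step 8 | (2S)-5,7-bis(benzyloxy)-8-[(2S)-7-(benzyloxy)-2-[3,4-bis(benzyloxy)phenyl]-4,5-bis{[diethoxy(methyl)silyl]oxy}-2H-chromen-3-yl]-2-[4-(benzyloxy)phenyl]-2,3-dihydro-4H-chromen-4-one | O=C1C[C@@H](c2ccc(OCc3ccccc3)cc2)Oc2c1c(OCc1ccccc1)cc(OCc1ccccc1)c2C1=C(O[Si](C)(OCC)OCC)c2c(O[Si](C)(OCC)OCC)cc(OCc3ccccc3)cc2O[C@H]1c1ccc(OCc2ccccc2)c(OCc2ccccc2)c1
F2 | step 6 | 5,7-bis(benzyloxy)-8-(trimethylstannyl)-4H-chromen-4-one | O=c1ccoc2c([Sn](C)(C)C)c(OCc3ccccc3)cc(OCc3ccccc3)c12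
F3 | step 7 | 3-[(2R)-5,7-bis(benzyloxy)-2-[4-(benzyloxy)phenyl]-4-oxo-3,4-dihydro-2H-chromen-8-yl]-7-(benzyloxy)-2-[3,4-bis(benzyloxy)phenyl]-5-hydroxy-4H-chromen-4-one | O=C1C[C@H](c2ccc(OCc3ccccc3)cc2)Oc2c1c(OCc1ccccc1)cc(OCc1ccccc1)c2-c1c(-c2ccc(OCc3ccccc3)c(OCc3ccccc3)c2)oc2cc(OCc3ccccc3)cc(O)c2c1=O
F4 | step 7 | (2R,3R)-3-[(2R)-5,7-bis(benzyloxy)-2-[4-(benzyloxy)phenyl]-4-oxo-3,4-dihydro-2H-chromen-8-yl]-7-(benzyloxy)-2-[3,4-bis(benzyloxy)phenyl]-5-hydroxy-2,3-dihydro-4H-chromen-4-one | O=C1C[C@H](c2ccc(OCc3ccccc3)cc2)Oc2c1c(OCc1ccccc1)cc(OCc1ccccc1)c2[C@H]1C(=O)c2c(O)cc(OCc3ccccc3)cc2O[C@H]1c1ccc(OCc2ccccc2)c(OCc2ccccc2)c1
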